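Equal product from the two hands is impossible in the summer run: at 2.50 min the left-handed product stands 13 percentage points above the right-handed product, against a scatter of 0.5 points.

common to all: racemization catalyst 15 mol%
- summer: left-handed substrate 10 mM; right-handed substrate 10 mM; solid reagent 4 equiv; run made earlier
- flask: left-handed substrate 20 mM; right-handed substrate 20 mM; solid reagent 4.00 equiv; time 12 min

summer run (percent of the left-handed substrate and right-handed substrate together charged)

| time / min | left-handed product / % | right-handed product / % |
|---|---|---|
| 0.333 | 1.4 | 0.2 |
| 0.833 | 6.1 | 2.8 |
| 1.50 | 12.2 | 6.3 |
| 2.50 | 21.9 | 9.3 |

(readings scatter by 0.5 percentage points)

- partner is single-handed; left-handed substrate and right-handed substrate are mirror images of each other, charged as a racemate, each of them at the stated concentration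
- given per volume of solution although it is solid: solid reagent
- the earlier runs were read with a standard deviation of 0.5 percentage points
- steps that have been proposed: partner -> decomposed reagent; partner + left-handed substrate -> left-handed product; solid reagent <-> partner; partner + right-handed substrate -> right-handed product; left-handed substrate + racemization catalyst <-> right-handed substrate + racemization catalyst
- at the start none of the solid reagent is in solution
- an excess is the difference of the two amounts in percent of their sum
- an excess is below zero if the other one leads
- no earlier run changes the charge of racemization catalyst; that part of a forecast is a guess
- the handed part of partner does not stay in what it makes, so the products of the two hands are mirror images too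

- excess of left-handed product over right-handed product in the product at 80 s
- excess of left-handed product over right-handed product in the product at 12 min
- part of the left-handed substrate and right-handed substrate charged together that has reacted at 12 min

The ratio of those two readings, 2.35, is read as the selectivity factor s: the left-handed product formed for each right-handed product while c(left-handed substrate) equals c(right-handed substrate), so that the product excess then stands at 40.4% and the left-handed product makes up s/(s+1) of what has reacted. This reckoning takes the racemization catalyst to keep the two substrates equal, a guess since no earlier run changes its charge, and so commits to that excess at both 80 s and 12 min.

The forecast, for which “The racemization rate is poorly defined, but doubled catalyst concentration helps”, gave 38% at 80 s, 28% at 12 min and 80% reacted, its late excess lying 12 points below this reckoning.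

The flask gives 41.9% at 80 s, 41.4% at 12 min and 80.8% reacted, so its late excess stands 13 points above the forecast.

    partner → decomposed reagent (k = 0.0200 /s)
    partner + left-handed substrate → left-handed product (k = 1.00 /M/s)
    solid reagent ⇌ partner, rate k3*(cs3 - [partner]) while solid is left; crystals form when [partner] > cs3 (solubility = 10.0 mM, k = 0.0220 /s)
    partner + right-handed substrate → right-handed product (k = 0.400 /M/s)
    left-handed substrate + racemization catalyst ⇌ right-handed substrate + racemization catalyst, rate k5*[racemization catalyst]*[left-handed substrate] forward; the back reaction follows from the equilibrium constant (k = 9.70 /M/s)

In this flask the two substrates relax by racemization with a half-life of 0.198 min at 12.0 min, short against the run time of 12 min, and they stand equal at the end, the left-handed substrate at 9.59% and the right-handed substrate at 9.61%, while 80.8% reacted reckons with s to 56.7% of left-handed product against 57.1% found. In a neighbour flask, the same recipe but with 1.00 equiv of solid reagent, 27.2% reacted reckons with s to 19.1% of left-handed product, and that neighbour flask holds 19.3%.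

Readings and results were computed for substances that don't exist.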